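The data are calculated on assumed constants; scatter was added.

Late in the autumn run, the flask asked about, target follows starting material at a nearly steady ratio, the quasi-steady-state ratio of a consumed intermediate. That ratio needs one small correction to give the crest.

| flask | starting material | remark | time |
|---|---|---|---|
| autumn | 0.86 M | the very flask that is asked about, followed so far |  |
| dawn | 0.43 M | run made earlier |  |
| flask | 0.86 M |  | 2.0 d |

| run | time / h | target / % | starting material / % |
|---|---|---|---|
| autumn | 1.00 | 6.5 | 84.9 |
| autumn | 1.50 | 8.3 | 80.5 |
| autumn | 3.00 | 10.1 | 67.8 |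
| autumn | 5.00 | 13.4 | 55.0 |
| autumn | 8.00 | 9.4 | 41.6 |
| autumn | 15.0 | 5.9 | 22.4 |
| autumn | 25.0 | 2.3 | 8.7 |
| dawn | 1.00 | 6.7 | 86.7 |
| dawn | 2.00 | 8.6 | 75.6 |
| dawn | 4.00 | 12.6 | 61.6 |
| dawn | 8.00 | 8.7 | 43.4 |
| dawn | 12.0 | 6.5 | 29.5 |
| dawn | 25.0 | 2.1 | 12.8 |
| dawn | 50.0 | 1.0 | 2.2 |

(scatter of a reading: 1 percentage point)



Each reading carries a standard deviation of 1 percentage point.

- when, up to 2.0 d, the flask holds most target
- the amount of target, in percent of the starting material charged, at that time

Reading the autumn table from the bottom, the last two rows give a tail ratio of 0.264, and starting material falls between them at 0.0946 h⁻¹. The top row gives the making rate: target formed per unit of starting material present, on the mean of the first hour, is 0.0703 h⁻¹.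

Target is lost at making rate over tail ratio plus the fall of starting material, 0.361 h⁻¹, which is faster than starting material falls. The tail ratio therefore overstates the crest, where making equals loss. The crest share, target over starting material at the moment target stops rising, is making rate over loss rate, 0.195.

The 5.00 h row gives an early fall of 0.120 h⁻¹. A two-step series then puts this reckoning's crest at 0.191 d, holding 11.3 % target.

The forecast says 0.19 d (0.14 d to 0.24 d) and 12.2 % (11 % to 13.5 %), starting from “Dawn and autumn agree when expressed as percentages”. Its target is higher than this reckoning's.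

The simulation gives 11.1 % at 0.168 d, inside both forecast ranges.

    starting material ⇌ target (K = 0.370, k = 0.00140 min⁻¹)
    starting material ⇌ isomer of the product A (K = 85.0, k = 5.10 × 10⁻⁴ min⁻¹)
    starting material ⇌ third isomer (K = 2.70, k = 3.00 × 10⁻⁴ min⁻¹)
    2 starting material → self-condensation product (k = 3.20 × 10⁻⁴ L mol⁻¹ min⁻¹)
    target → over-reaction product (k = 0.00360 min⁻¹)
    target ⇌ isomer of the product B (K = 20.0, k = 5.10 × 10⁻⁵ min⁻¹)

At that time the flask holds 59.0 % starting material, so target over starting material stands at 0.188, beside the crest share of 0.195. The neighbour flask charged at 2.1 M crests at 10.2 %, below the forecast's low end of 11 %, so a run at that charge would put the forecast out of range. Taken at the 0.188 of the asked flask, that crest means about 54.3 % starting material at its top.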